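The route rests on cutting the aryl ether bond O1–C8a of the dihydropyran ring, with the C2 carbinol stereocentre set beforehand by a Sharpless epoxidation of geranylgeraniol. The key step exploits the two phenolic oxygens on C7 and C8 that flank C8a. An open-chain 7-hydroxy-8-methoxy arene (a guaiacol), carrying the tertiary alcohol on a two-carbon tether at C4a, is oxidised to its masked ortho-benzoquinone, in which C8a is the δ-carbon of a dienone. The tertiary alkoxide adds there and loss of methanol restores the benzene ring. One operation thus turns an aryl C–H bond into the ring C–O bond and closes the pyran ring last, without touching C2.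

Key step: step 6

Remark: by the CIP rules (O1 > C3 > C1' of the side chain > CH3) the target is the (2S)-chroman; ring atoms are numbered as in the chroman (O1, C2, C3, C4, C4a, C5 to C8, C8a), and all-E geranylgeraniol is taken as the commercial C20 starting material.

Step 1
Reactants: 1 (2E,6E,10E)-geranylgeraniol
Product: 2 (2S,3S)-2,3-epoxygeranylgeraniol
Conditions: Ti(OiPr)4 (5 mol %), L-(+)-diethyl tartrate (7.5 mol %), t-BuOOH (anhydrous), 4 Å MS, CH2Cl2, −20 °C
Reagents that add atoms: tert-butyl hydroperoxide, CC(C)(C)OO
Why: Sharpless asymmetric epoxidation: the catalyst formed from Ti(OiPr)4 and the tartrate binds the allylic hydroxyl, so only the 2,3-alkene of the tetraene should be epoxidised, and L-(+)-diethyl tartrate delivers oxygen to the face that gives the (2S,3S)-epoxide (as for geraniol), which fixes the tertiary C–O stereocentre that becomes C2 of the chroman.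

Step 2
Reactants: 2 (2S,3S)-2,3-epoxygeranylgeraniol
Product: 3 (2R,3S)-2,3-epoxygeranylgeranyl iodide
Conditions: PPh3, imidazole, I2, Et2O/MeCN, 0 °C
Reagents that add atoms: iodine, II
Why: Appel-type iodination (Garegg–Samuelsson conditions): the primary alcohol is displaced by iodide at C1 via the oxyphosphonium salt under imidazole buffering, which should leave the trisubstituted epoxide and both stereocentres untouched (the C2 descriptor changes only because iodine raises the priority of C1).

Step 3
Reactants: 3 (2R,3S)-2,3-epoxygeranylgeranyl iodide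
Product: 4 (S)-geranyllinalool
Conditions: Zn dust, AcOH, EtOH, 0 °C → rt
Reagents that add atoms: none
Why: Zinc-mediated reductive ring opening (β-elimination of an organozinc): zinc inserts into the C–I bond and the epoxide C2–O bond is expelled, giving the transposed tertiary allylic alcohol with the C3–O bond intact, hence (S) with retention.

Step 4
Reactants: 5 2-methoxy-5-methylphenol
Product: 6 4-bromo-2-methoxy-5-methylphenol
Conditions: NBS (1.0 equiv), MeCN, 0 °C
Reagents that add atoms: N-bromosuccinimide, O=C1CCC(=O)N1Br
Why: Electrophilic aromatic bromination: the free hydroxyl is the strongest director and its para position (also ortho to the methyl group) is the most activated and least hindered site, so one equivalent of NBS should give the 4-bromide.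

Step 5
Reactants: 4 (S)-geranyllinalool; 6 4-bromo-2-methoxy-5-methylphenol
Product: 8 4-[(3S,6E,10E)-3-hydroxy-3,7,11,15-tetramethylhexadeca-6,10,14-trien-1-yl]-2-methoxy-5-methylphenol, via B-alkyl-9-BBN borane 7 (not isolated)
Conditions: 9-BBN (1.2 equiv), THF, 0 °C → rt; then 6, PdCl2(dppf) (5 mol %), 3 M aq NaOH, THF, 65 °C
Reagents that add atoms: none
Why: Hydroboration followed by B-alkyl Suzuki–Miyaura coupling: 9-BBN adds anti-Markovnikov to the monosubstituted vinyl group far faster than to the three trisubstituted alkenes (and reacts only slowly with the tertiary hydroxyl), and the primary alkylborane should couple with the aryl bromide under aqueous base without touching the stereocentre.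

Step 6
Reactants: 8 4-[(3S,6E,10E)-3-hydroxy-3,7,11,15-tetramethylhexadeca-6,10,14-trien-1-yl]-2-methoxy-5-methylphenol
Product: 11 (2S)-8-methoxy-2,5-dimethyl-2-[(3E,7E)-4,8,12-trimethyltrideca-3,7,11-trien-1-yl]-3,4-dihydro-2H-chromen-7-ol, via masked ortho-benzoquinone ketal 9 (not isolated), via cyclised dienol ketal 10 (not isolated)
Conditions: PhI(OAc)2 (1.05 equiv), MeOH, −20 °C; aq NaHCO3 wash, solvent switch to THF; KN(SiMe3)2 (1.1 equiv), −78 → −20 °C; AcOH, → rt
Reagents that add atoms: methanol, CO (one of the two ketal methoxy groups of 9 is retained at C8, the other leaves again as methanol)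
Why: PhI(OAc)2 oxidises the C7 phenol and methanol captures the resulting cation at C8, the ortho carbon stabilised by its methoxy group, giving the 6,6-dimethoxycyclohexa-2,4-dienone 9 in which C8a is the δ-carbon of the C7 dienone; the potassium alkoxide of the tertiary alcohol then adds to C8a (1,6-oxa-Michael addition), and on acidification dienol 10 ionises a ketal methoxy group at C8 and loses the C8a proton, which restores the benzene ring. The closest known reaction type is the oxidative nucleophilic substitution of 2-alkoxyphenols through orthoquinone monoketals (oxygen heterocyclisation of orthoquinol acetates by a tethered alkoxide), supported by the cyclisation of hydroxyalkyl quinones to chromanols. The dihydropyran ring closes in the 6-endo-trig mode, with oxygen attacking C8a of the C4a=C8a double bond that carries the tether. No new stereocentre survives (C8a is sp3 only in 10), and C2 keeps its (S) configuration because no bond to it is made or broken. The step needs site selectivity in the oxidation (C8 rather than the para carbon C4a) and regioselectivity in the addition (C8a rather than C5): the methoxy group secures the first, and the methyl group on C5 the second, since an adduct at C5 is hindered, cannot aromatise and reverts, whereas the C8a adduct is drained irreversibly by loss of methanol. The low temperature and the absence of strong acid should keep the three trisubstituted alkenes out of the reaction.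

Step 7
Reactants: 11 (2S)-8-methoxy-2,5-dimethyl-2-[(3E,7E)-4,8,12-trimethyltrideca-3,7,11-trien-1-yl]-3,4-dihydro-2H-chromen-7-ol
Product: 13 (2S)-2,5-dimethyl-2-[(3E,7E)-4,8,12-trimethyltrideca-3,7,11-trien-1-yl]-3,4-dihydro-2H-chromene-7,8-diol, via ortho-quinone 12 (not isolated)
Conditions: IBX (1.2 equiv), THF/DMF, 0 °C → rt; then aq Na2S2O4, EtOAc, rt, under argon
Reagents that add atoms: 2-iodoxybenzoic acid (IBX), O=C1OI(=O)(O)c2ccccc12
Why: IBX-mediated oxidative demethylation of a 2-methoxyphenol: IBX bound at the C7 hydroxyl transfers oxygen to the methoxy-bearing ortho carbon C8, methanol is lost to give ortho-quinone 12, and dithionite reduces it in the same flask to the catechol, under neutral conditions that should spare the alkenes, the chroman ether and C2.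

Compound list
1 | (2E,6E,10E)-geranylgeraniol, (2E,6E,10E)-3,7,11,15-tetramethylhexadeca-2,6,10,14-tetraen-1-ol | CC(C)=CCC/C(C)=C/CC/C(C)=C/CC/C(C)=C/CO | starting material
2 | (2S,3S)-2,3-epoxygeranylgeraniol, (2S,3S,6E,10E)-2,3-epoxy-3,7,11,15-tetramethylhexadeca-6,10,14-trien-1-ol | CC(C)=CCC/C(C)=C/CC/C(C)=C/CC[C@]1(C)O[C@H]1CO | intermediate
3 | (2R,3S)-2,3-epoxygeranylgeranyl iodide, (2R,3S,6E,10E)-2,3-epoxy-1-iodo-3,7,11,15-tetramethylhexadeca-6,10,14-triene | CC(C)=CCC/C(C)=C/CC/C(C)=C/CC[C@]1(C)O[C@H]1CI | intermediate
4 | (S)-geranyllinalool, (3S,6E,10E)-3,7,11,15-tetramethylhexadeca-1,6,10,14-tetraen-3-ol | CC(C)=CCC/C(C)=C/CC/C(C)=C/CC[C@](C)(O)C=C | intermediate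
5 | 2-methoxy-5-methylphenol | COc1ccc(C)cc1O | starting material
6 | 4-bromo-2-methoxy-5-methylphenol | COc1cc(Br)c(C)cc1O | intermediate
7 | B-alkyl-9-BBN borane from 4 (9-borabicyclo[3.3.1]nonan-9-yl on C1 of the side chain, tertiary alcohol free; formed in the flask) | CC(C)=CCC/C(C)=C/CC/C(C)=C/CC[C@](C)(O)CCB1C2CCCC1CCC2 | intermediate
8 | 4-[(3S,6E,10E)-3-hydroxy-3,7,11,15-tetramethylhexadeca-6,10,14-trien-1-yl]-2-methoxy-5-methylphenol | CC(C)=CCC/C(C)=C/CC/C(C)=C/CC[C@](C)(O)CCc1cc(OC)c(O)cc1C | intermediate
9 | masked ortho-benzoquinone, 4-[(3S,6E,10E)-3-hydroxy-3,7,11,15-tetramethylhexadeca-6,10,14-trien-1-yl]-6,6-dimethoxy-3-methylcyclohexa-2,4-dien-1-one (formed in the flask) | CC(C)=CCC/C(C)=C/CC/C(C)=C/CC[C@](C)(O)CCC1=CC(OC)(OC)C(=O)C=C1C | intermediate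
10 | cyclised dienol ketal, (2S)-8,8-dimethoxy-2,5-dimethyl-2-[(3E,7E)-4,8,12-trimethyltrideca-3,7,11-trien-1-yl]-3,4,8,8a-tetrahydro-2H-chromen-7-ol (C8a configuration undefined; formed in the flask) | CC(C)=CCC/C(C)=C/CC/C(C)=C/CC[C@@]1(C)CCC2=C(C)C=C(O)C(OC)(OC)C2O1 | intermediate
11 | (2S)-8-methoxy-2,5-dimethyl-2-[(3E,7E)-4,8,12-trimethyltrideca-3,7,11-trien-1-yl]-3,4-dihydro-2H-chromen-7-ol | CC(C)=CCC/C(C)=C/CC/C(C)=C/CC[C@@]1(C)CCc2c(C)cc(O)c(OC)c2O1 | intermediate
12 | (2S)-2,5-dimethyl-2-[(3E,7E)-4,8,12-trimethyltrideca-3,7,11-trien-1-yl]-3,4-dihydro-2H-chromene-7,8-dione (formed in the flask) | CC(C)=CCC/C(C)=C/CC/C(C)=C/CC[C@@]1(C)CCC2=C(O1)C(=O)C(=O)C=C2C | intermediate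
13 | (2S)-2,5-dimethyl-2-[(3E,7E)-4,8,12-trimethyltrideca-3,7,11-trien-1-yl]-3,4-dihydro-2H-chromene-7,8-diol | CC(C)=CCC/C(C)=C/CC/C(C)=C/CC[C@@]1(C)CCc2c(C)cc(O)c(O)c2O1 | target

Total step count: 7. Longest linear sequence: 6 steps (steps 1, 2, 3, 5, 6, 7).

Steps most likely to fail

1. Step 6. The alkoxide may add at C5 instead of C8a, or the addition may revert before aromatisation. Dienone 9 may dimerise by [4+2] cycloaddition, or the oxidised phenol may be captured at the para carbon C4a instead of C8. The fallback makes the O1–C8a bond by a palladium-catalysed aryl etherification of an aryl chloride instead of by conjugate addition. It sets out from 6 (and from borane 7, made from 4 as in step 5) and comes back at 11. Phenol 6 would be protected with MOMCl and iPr2NEt as 1-bromo-5-methoxy-4-(methoxymethoxy)-2-methylbenzene F1. Deprotonation of the position between bromine and methoxy with LiN(iPr)2 at −78 °C and quench with C2Cl6 should give 1-bromo-2-chloro-3-methoxy-4-(methoxymethoxy)-6-methylbenzene F2. B-alkyl Suzuki–Miyaura coupling of 7 at the C–Br bond of F2 (Pd(OAc)2, SPhos, aq NaOH, THF, 65 °C) should give (3S,6E,10E)-1-[2-chloro-3-methoxy-4-(methoxymethoxy)-6-methylphenyl]-3,7,11,15-tetramethylhexadeca-6,10,14-trien-3-ol F3. Intramolecular C–O coupling of the tertiary alcohol with the aryl chloride (Pd(OAc)2, a bulky di-tert-butyl biaryl phosphine, Cs2CO3, toluene, 80 °C) should give (2S)-8-methoxy-7-(methoxymethoxy)-2,5-dimethyl-2-[(3E,7E)-4,8,12-trimethyltrideca-3,7,11-trien-1-yl]-3,4-dihydro-2H-chromene F4. Removal of the MOM group (PPTS, MeOH, 50 °C) returns to 11.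

2. Step 7. Oxygen may be transferred to the free ortho position C6 instead of C8, and quinone 12 may tautomerise to a quinone methide or be oxidised further before it is reduced. The fallback removes the methyl group without any oxidation, by SN2 attack of a thiolate on the methyl carbon. It sets out from 11 and comes back at 13: NaSEt in degassed DMF at 130 °C, then acidic work-up under argon. No new compound is needed.

3. Step 5. Oxidative addition into the electron-rich, ortho-substituted bromophenoxide may be slow, and protodeboronation of 7 may then compete. The fallback makes the same C4–C4a bond by a Mizoroki–Heck reaction. It sets out from 4 and 6 and comes back at 8. Pd(OAc)2, P(o-tol)3 and Et3N in DMF at 100 °C should give 4-[(1E,3S,6E,10E)-3-hydroxy-3,7,11,15-tetramethylhexadeca-1,6,10,14-tetraen-1-yl]-2-methoxy-5-methylphenol F5. Diimide (from 2-nitrobenzenesulfonyl hydrazide and Et3N, CH2Cl2, rt) reduces the disubstituted styrene-type alkene much faster than the trisubstituted ones and returns to 8.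

Further compounds
F1 | step 6 | 1-bromo-5-methoxy-4-(methoxymethoxy)-2-methylbenzene | COCOc1cc(C)c(Br)cc1OC
F2 | step 6 | 1-bromo-2-chloro-3-methoxy-4-(methoxymethoxy)-6-methylbenzene | COCOc1cc(C)c(Br)c(Cl)c1OC
F3 | step 6 | (3S,6E,10E)-1-[2-chloro-3-methoxy-4-(methoxymethoxy)-6-methylphenyl]-3,7,11,15-tetramethylhexadeca-6,10,14-trien-3-ol | CC(C)=CCC/C(C)=C/CC/C(C)=C/CC[C@](C)(O)CCc1c(C)cc(OCOC)c(OC)c1Cl
F4 | step 6 | (2S)-8-methoxy-7-(methoxymethoxy)-2,5-dimethyl-2-[(3E,7E)-4,8,12-trimethyltrideca-3,7,11-trien-1-yl]-3,4-dihydro-2H-chromene | CC(C)=CCC/C(C)=C/CC/C(C)=C/CC[C@@]1(C)CCc2c(C)cc(OCOC)c(OC)c2O1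
F0 | step 7 | none | none
F5 | step 5 | 4-[(1E,3S,6E,10E)-3-hydroxy-3,7,11,15-tetramethylhexadeca-1,6,10,14-tetraen-1-yl]-2-methoxy-5-methylphenol | CC(C)=CCC/C(C)=C/CC/C(C)=C/CC[C@](C)(O)/C=C/c1cc(OC)c(O)cc1C
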